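Do not try to lay the west and north-west runs on one curve of enzyme loading times time. It cannot be done, for north-west at 0.833 d has had less of that product than west at 4.00 d and yet holds 22.3% of target against 10.2%, a gap of 12 percentage points on a scatter of 1 point.

the same everywhere: starting material 20 mM
- west: second substrate 1 equiv; enzyme 0.01 mol%; run made earlier
- north-west: second substrate 1 equiv; enzyme 0.04 mol%; run made earlier
- flask: second substrate 1.00 equiv; enzyme 0.02 mol%; time 8.0 d

| run | time / d | target / % |
|---|---|---|
| west | 0.333 | 4.1 |
| west | 0.833 | 4.8 |
| west | 2.08 | 12.7 |
| west | 4.00 | 10.2 |
| west | 10.0 | 2.5 |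
| north-west | 0.333 | 10.4 |
| north-west | 0.833 | 22.3 |
| north-west | 2.08 | 16.8 |
| north-west | 4.00 | 9.2 |
| north-west | 10.0 | 1.0 |

(each reading ± 1 percentage point)

- the best time, 8.0 d at the latest, for target
- the amount of target, in percent of the starting material charged, at that time

Decide the next charge instead by what a step in enzyme buys. Take the highest readings, 12.7% in west and 22.3% in north-west, and divide the logarithm of their ratio by the logarithm of the loading ratio, which gives n = 0.406, the peak order, the power of the enzyme loading to which the height of the target peak rises. A factor of 4.00 in enzyme thus bought a factor of 1.76 in peak, so n stands below first order. Charge twice the west loading, and my reckoning from n puts the flask's peak at 16.8%, while the same reckoning on the times of those readings puts it at 1.32 d. West fell from 12.7% at 2.08 d to 2.5% at 10.0 d, so plan to stop the flask near the reckoned peak time and do not wait for the 8.0 d allowed. The forecast, for a flask that “lies midway on a log scale”, says 16% at 1.7 d, which is lower and later than my reckoning.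

The flask gives 17.1% at 1.48 d.

    complex B → enzyme + second product (k = 0.0682 /s)
    complex A ⇌ enzyme + target (K = 0.00860 M, k = 0.0485 /s)
    2 second substrate → homo dimer (k = 0.00109 /M/s)
    starting material → uncatalysed product (k = 6.16 × 10⁻⁶ /s)
    starting material + enzyme ⇌ complex A (K = 56.9 /M, k = 609 /M/s)
    second substrate + enzyme ⇌ complex B (K = 300 /M, k = 204 /M/s)

Carried forward, n gave 16.8% for this flask, which reached 17.1%. For the neighbouring flask with 0.05 mol% of enzyme, n gives 24.4%, and that flask reaches 22.8%. The largest single effect on the height of this flask's peak is the back reaction of complex A to starting material + enzyme : in the simulated run without that back reaction, the highest target rises from 17.1% to 76.8%.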